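**Retrosynthetic overview**
1. Target 25 ⇐ Schenck ene reaction of singlet oxygen on the C4=C5 alkene of 24 (O to C5, H from C15). The acrylate C11–C13 ⇐ methoxycarbonylation of the enol triflate of a C7 acetyl group; 3β-ester ⇐ Luche reduction; 8β-acetate ⇐ trans-diaxial iodoacetoxylation of the C8=C9 alkene.
2. 4-En-3-one 16 ⇐ loss of the C4 oxygen from cis-octalone 13 ⇐ anionic oxy-Cope rearrangement of the 2-vinylbicyclo[2.2.2]oct-5-en-2-ol 10 (C1–C10 formed, C3–C8 broken).
3. 10 ⇐ vinylmagnesium bromide + bicyclooctenone 8 ⇐ endo Diels–Alder adduct of methyl vinyl ketone with the Wessely quinol acetate of 2,4-dimethylphenol. The acetyl group is masked, and the racemate resolved, as its (2R,3R)-butane-2,3-diol ketal, so that C7 carries no acidic C–H in the key step.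
4. Ring order: ring B first (the cyclohexene ring of the bicycle, from the Diels–Alder step), ring A second (closed in the oxy-Cope step).
5. Structural feature: in ring B the C7 side chain and the C10 methyl C14 are cis, 1,4 across the ring. The endo adduct locks this relationship in a rigid bicycle before C10 becomes quaternary.

Key step: step 7

Remark: decalin locants follow eudesmane numbering (ring A = C1–C5, C10; ring B = C5–C10; C14 on C10, C15 on C4, C11–C13 on C7). Methyl vinyl ketone is assumed to add to 2 syn to the acetoxy group; since C4 later becomes trigonal, this fixes only the elimination geometry of step 9. Compounds 2 and 4 are racemic (one enantiomer drawn); everything from 6 on is a single enantiomer.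

**Step 1**
Reactants: 1 2,4-dimethylphenol
Product: 2 rac-6-acetoxy-4,6-dimethylcyclohexa-2,4-dien-1-one
Conditions: Pb(OAc)4, AcOH, rt
Reagents that add atoms: lead tetraacetate, CC(=O)O[Pb](OC(C)=O)(OC(C)=O)OC(C)=O
Why: Wessely acetoxylation (oxidative dearomatisation): the aryloxy–lead triacetate delivers acetate to the methyl-bearing ortho carbon and gives the ortho-quinol acetate; the quaternary centre forms as a racemate, which is accepted because step 3 resolves the material.

**Step 2**
Reactants: 2 rac-6-acetoxy-4,6-dimethylcyclohexa-2,4-dien-1-one; 3 methyl vinyl ketone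
Product: 4 rac-7-endo-acetyl-3,5-dimethyl-2-oxobicyclo[2.2.2]oct-5-en-3-yl acetate
Conditions: 3 (excess), BHT (cat.), toluene, 80 °C
Reagents that add atoms: none
Why: Diels–Alder reaction of the cyclohexa-2,4-dienone: the acetyl-bearing carbon bonds to the diene terminus next to the ring carbonyl ("ortho" orientation), the acetyl group sits endo (syn to the new C5=C6 bridge) and the dienophile approaches the face that carries the acetoxy group, which sets C1, C4 and C7 relative to C3.

**Step 3**
Reactants: 4 rac-7-endo-acetyl-3,5-dimethyl-2-oxobicyclo[2.2.2]oct-5-en-3-yl acetate; 5 (2R,3R)-butane-2,3-diol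
Product: 6 3,5-dimethyl-2-oxo-7-endo-[(4R,5R)-2,4,5-trimethyl-1,3-dioxolan-2-yl]bicyclo[2.2.2]oct-5-en-3-yl acetate (single diastereomer)
Conditions: 5, HC(OMe)3, camphorsulfonic acid (cat.), CH2Cl2, 0 °C → rt; separation of the two diastereomers (chromatography or crystallisation)
Reagents that add atoms: none
Why: acid-catalysed ketalisation, selective for the unhindered methyl ketone over the bridge ketone flanked by a quaternary carbon and a bridgehead; the C2-symmetric diol creates no new stereocentre, so racemic 4 gives two diastereomeric ketals and the one with the bicycle configuration shown is kept (resolution through covalent diastereomers, configuration to be confirmed crystallographically), and the ketal also removes the acidic C–H next to the acetyl group before any base is used.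

**Step 4**
Reactants: 6 3,5-dimethyl-2-oxo-7-endo-[(4R,5R)-2,4,5-trimethyl-1,3-dioxolan-2-yl]bicyclo[2.2.2]oct-5-en-3-yl acetate
Product: 7 3-hydroxy-3,5-dimethyl-7-endo-[(4R,5R)-2,4,5-trimethyl-1,3-dioxolan-2-yl]bicyclo[2.2.2]oct-5-en-2-one
Conditions: K2CO3 (cat.), MeOH, 0 °C
Reagents that add atoms: none
Why: base-catalysed transesterification (methanolysis) of the tertiary acetate, activated by the adjacent ketone; the ketone has no enolisable α-hydrogen (quaternary C3, bridgehead C1) and no stereocentre is touched.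

**Step 5**
Reactants: 7 3-hydroxy-3,5-dimethyl-7-endo-[(4R,5R)-2,4,5-trimethyl-1,3-dioxolan-2-yl]bicyclo[2.2.2]oct-5-en-2-one
Product: 8 3,5-dimethyl-3-(triethylsilyloxy)-7-endo-[(4R,5R)-2,4,5-trimethyl-1,3-dioxolan-2-yl]bicyclo[2.2.2]oct-5-en-2-one
Conditions: Et3SiOTf, 2,6-lutidine, CH2Cl2, −78 → 0 °C
Reagents that add atoms: triethylsilyl trifluoromethanesulfonate, CC[Si](CC)(CC)OS(=O)(=O)C(F)(F)F
Why: silylation of a hindered tertiary alcohol with a silyl triflate and a hindered pyridine base; ketals of ketones tolerate these conditions.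

**Step 6**
Reactants: 8 3,5-dimethyl-3-(triethylsilyloxy)-7-endo-[(4R,5R)-2,4,5-trimethyl-1,3-dioxolan-2-yl]bicyclo[2.2.2]oct-5-en-2-one; 9 vinylmagnesium bromide
Product: 10 3,5-dimethyl-3-(triethylsilyloxy)-7-endo-[(4R,5R)-2,4,5-trimethyl-1,3-dioxolan-2-yl]-2-vinylbicyclo[2.2.2]oct-5-en-2-ol (vinyl syn to the C5=C6 bridge, 2-OH cis to 3-OSiEt3)
Conditions: 9, THF, −78 → −20 °C; aq NH4Cl
Reagents that add atoms: none
Why: Grignard 1,2-addition to a non-enolisable ketone; the nucleophile enters from the face of the C5=C6 bridge, which is more open than the face guarded by the C7–C8 ethano bridge and the silyloxy group, so the vinyl group ends syn to the alkene bridge as the rearrangement requires.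

**Step 7**
Reactants: 10 3,5-dimethyl-3-(triethylsilyloxy)-7-endo-[(4R,5R)-2,4,5-trimethyl-1,3-dioxolan-2-yl]-2-vinylbicyclo[2.2.2]oct-5-en-2-ol
Product: 13 4α-(triethylsilyloxy)-11,11-[(2R,3R)-butane-2,3-diyldioxy]-12-nor-5β-eudesm-8-en-3-one (cis-fused), via potassium alkoxide 11 (not isolated), via potassium enolate 12 (not isolated)
Conditions: KN(SiMe3)2, 18-crown-6, THF, 0 °C → rt; aq NH4Cl, −78 °C
Reagents that add atoms: potassium bis(trimethylsilyl)amide, C[Si](C)(C)[N-][Si](C)(C)C.[K+] (its potassium stays only in intermediates 11 and 12)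
Why: Deprotonation gives a crown-separated potassium alkoxide whose oxyanion weakens the adjacent C3–C8 bond, so a charge-accelerated [3,3] sigmatropic shift forms C1–C10 and cleaves C3–C8 to give the C2=C3 enolate and the C8=C9 alkene. The closest known reaction type is the anionic oxy-Cope rearrangement of 2-vinylbicyclo[2.2.2]oct-5-en-2-ols to cis-fused octalones. Ring A closes as a six-membered carbocycle by this sigmatropic C–C bond formation through the boat-like transition state that the bicycle enforces, while ring B is the former cyclohexene ring of the bicycle. The new quaternary stereocentre C10 is controlled by the bicycle: the vinyl group is tethered through C3 on one flank of the C9=C10 bridge, so C1 can bond to C10 only on that face, which makes the ring fusion cis and leaves C14 cis to the C7 substituent set in the Diels–Alder step. The step needs the [3,3] path to outrun fragmentation and [1,3] shift and needs C7 to stay intact; the syn vinyl group and the non-enolisable dioxolane at C7 secure this, and silyl transfer between the two cis oxygens is reversible and unproductive. Protonation of the enolate at C2 creates no stereocentre.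

**Step 8**
Reactants: 13 4α-(triethylsilyloxy)-11,11-[(2R,3R)-butane-2,3-diyldioxy]-12-nor-5β-eudesm-8-en-3-one
Product: 14 4α-hydroxy-11,11-[(2R,3R)-butane-2,3-diyldioxy]-12-nor-5β-eudesm-8-en-3-one
Conditions: HF·pyridine, pyridine/THF, 0 °C → rt
Reagents that add atoms: none
Why: fluoride-driven Si–O cleavage of the tertiary triethylsilyl ether under buffered, non-basic conditions that spare the ketal and should not rearrange the ketol.

**Step 9**
Reactants: 14 4α-hydroxy-11,11-[(2R,3R)-butane-2,3-diyldioxy]-12-nor-5β-eudesm-8-en-3-one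
Product: 16 11,11-[(2R,3R)-butane-2,3-diyldioxy]-12-noreudesma-4,8-dien-3-one, via chlorosulfite ester 15 (not isolated)
Conditions: SOCl2, pyridine, CH2Cl2, −20 → 0 °C
Reagents that add atoms: thionyl chloride, O=S(Cl)Cl (its atoms stay only in intermediate 15)
Why: dehydration of a tertiary alcohol through its chlorosulfite by base-induced anti elimination (E2); in the favoured conformer of the cis-decalin (the other would hold C14 and C15 syn-diaxial) the 4α C–O bond and the 5β C–H bond are trans-diaxial, so elimination should run toward C5 and give the conjugated tetrasubstituted enone, erasing the C4 and C5 stereocentres.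

**Step 10**
Reactants: 16 11,11-[(2R,3R)-butane-2,3-diyldioxy]-12-noreudesma-4,8-dien-3-one
Product: 17 8β-acetoxy-9α-iodo-11,11-[(2R,3R)-butane-2,3-diyldioxy]-12-noreudesm-4-en-3-one
Conditions: N-iodosuccinimide, AcOH, CH2Cl2, 0 °C → rt, dark
Reagents that add atoms: N-iodosuccinimide, O=C1CCC(=O)N1I; acetic acid, CC(=O)O
Why: electrophilic iodoacetoxylation of the only electron-rich alkene (the enone double bond is deactivated); the iodonium ion forms on the α face, anti to C14 and the C7 substituent, and is opened trans-diaxially (Fürst–Plattner rule) by acetate at C8 from the β face and not at the neopentyl C9, which sets the axial 8β-acetoxy group cis to the C7 side chain.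

**Step 11**
Reactants: 17 8β-acetoxy-9α-iodo-11,11-[(2R,3R)-butane-2,3-diyldioxy]-12-noreudesm-4-en-3-one
Product: 18 8β-acetoxy-11,11-[(2R,3R)-butane-2,3-diyldioxy]-12-noreudesm-4-en-3-one
Conditions: Bu3SnH, AIBN (cat.), toluene, 80 °C
Reagents that add atoms: none
Why: radical chain dehalogenation; iodine abstraction by the stannyl radical is far faster than its addition to the enone, the β-acetoxyalkyl radical does not fragment, and C8 is not touched.

**Step 12**
Reactants: 18 8β-acetoxy-11,11-[(2R,3R)-butane-2,3-diyldioxy]-12-noreudesm-4-en-3-one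
Product: 19 8β-acetoxy-11,11-[(2R,3R)-butane-2,3-diyldioxy]-12-noreudesm-4-en-3β-ol
Conditions: NaBH4, CeCl3·7H2O, MeOH, −40 °C
Reagents that add atoms: none
Why: Luche 1,2-reduction of the enone; hydride adds axially from the α face of the half-chair ring A, opposite C14, to give the pseudo-equatorial 3β-alcohol, while the acetate and the ketal are inert.

**Step 13**
Reactants: 19 8β-acetoxy-11,11-[(2R,3R)-butane-2,3-diyldioxy]-12-noreudesm-4-en-3β-ol
Product: 20 8β-acetoxy-3β-(isobutyryloxy)-11,11-[(2R,3R)-butane-2,3-diyldioxy]-12-noreudesm-4-ene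
Conditions: i-PrCOCl, pyridine, DMAP (cat.), CH2Cl2, 0 °C → rt
Reagents that add atoms: isobutyryl chloride, CC(C)C(=O)Cl
Why: DMAP-catalysed O-acylation of the secondary allylic alcohol with retention at C3.

**Step 14**
Reactants: 20 8β-acetoxy-3β-(isobutyryloxy)-11,11-[(2R,3R)-butane-2,3-diyldioxy]-12-noreudesm-4-ene
Product: 21 8β-acetoxy-3β-(isobutyryloxy)-12-noreudesm-4-en-11-one
Conditions: pyridinium p-toluenesulfonate, acetone/H2O, 50 °C
Reagents that add atoms: water, O
Why: mild acid-catalysed ketal hydrolysis, with an acid too weak to ionise the allylic isobutyrate; C7, now α to a ketone, already holds the equatorial and thermodynamically preferred configuration.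

**Step 15**
Reactants: 21 8β-acetoxy-3β-(isobutyryloxy)-12-noreudesm-4-en-11-one
Product: 23 8β-acetoxy-3β-(isobutyryloxy)-12-noreudesma-4,11(13)-dien-11-yl trifluoromethanesulfonate, via potassium enolate 22 (not isolated)
Conditions: PhNTf2, then KN(SiMe3)2, THF, −78 °C; aq NH4Cl
Reagents that add atoms: N-phenylbis(trifluoromethanesulfonimide), O=S(=O)(N(c1ccccc1)S(=O)(=O)C(F)(F)F)C(F)(F)F; potassium bis(trimethylsilyl)amide, C[Si](C)(C)[N-][Si](C)(C)C.[K+] (its potassium stays only in intermediate 22)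
Why: kinetic enolate formation at the methyl group (less hindered than the tertiary C7–H) and O-sulfonylation to the terminal enol triflate; the base is added to the ketone in the presence of the triflating agent so that the enolate is trapped before it can attack the neighbouring acetate or equilibrate to C7 and expel it.

**Step 16**
Reactants: 23 8β-acetoxy-3β-(isobutyryloxy)-12-noreudesma-4,11(13)-dien-11-yl trifluoromethanesulfonate
Product: 24 methyl 8β-acetoxy-3β-(isobutyryloxy)eudesma-4,11(13)-dien-12-oate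
Conditions: Pd(OAc)2 (cat.), PPh3, Et3N, CO (1 atm), MeOH/DMF, 40 °C
Reagents that add atoms: carbon monoxide, [C-]#[O+]; methanol, CO
Why: palladium-catalysed alkoxycarbonylation of an alkenyl triflate: oxidative addition to zerovalent palladium formed in situ, CO insertion and methanolysis of the acyl–palladium species give the α-substituted acrylate; the 8β-oxygen is already acetylated, so no lactone can form, and the hindered allylic ester should not ionise.

**Step 17**
Reactants: 24 methyl 8β-acetoxy-3β-(isobutyryloxy)eudesma-4,11(13)-dien-12-oate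
Product: 25 methyl 8β-acetoxy-5α-hydroperoxy-3β-(isobutyryloxy)eudesma-4(15),11(13)-dien-12-oate
Conditions: O2, tetraphenylporphyrin (cat.), visible light, CH2Cl2, −20 °C
Reagents that add atoms: dioxygen, O=O
Why: Schenck ene reaction of singlet oxygen with the electron-rich tetrasubstituted C4=C5 alkene (the acrylate is inert); oxygen attacks the α face, anti to the axial C14 methyl, and of the allylic hydrogens on that face only those of C15 are freely aligned (C6–Hα lies near the alkene plane, C3–Hα is geminal to the acyloxy group), so O should bond to C5 and the double bond move to C4=C15, setting the 5α-hydroperoxide.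

**Compound list**
1 | 2,4-dimethylphenol | Cc1ccc(O)c(C)c1 | starting material
2 | rac-6-acetoxy-4,6-dimethylcyclohexa-2,4-dien-1-one | CC(=O)OC1(C)C=C(C)C=CC1=O | intermediate
3 | methyl vinyl ketone (but-3-en-2-one) | C=CC(C)=O | starting material
4 | rac-7-endo-acetyl-3,5-dimethyl-2-oxobicyclo[2.2.2]oct-5-en-3-yl acetate (acetyl syn, acetoxy anti to the C5=C6 bridge; racemate, the enantiomer carried on is drawn) | O=C1[C@@](C)(OC(C)=O)[C@H]2C[C@H](C(C)=O)[C@@H]1C=C2C | intermediate
5 | (2R,3R)-butane-2,3-diol | C[C@@H](O)[C@@H](C)O | starting material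
6 | 3,5-dimethyl-2-oxo-7-endo-[(4R,5R)-2,4,5-trimethyl-1,3-dioxolan-2-yl]bicyclo[2.2.2]oct-5-en-3-yl acetate | O=C1[C@@](C)(OC(C)=O)[C@H]2C[C@H](C3(C)O[C@H](C)[C@@H](C)O3)[C@@H]1C=C2C | intermediate
7 | 3-hydroxy-3,5-dimethyl-7-endo-[(4R,5R)-2,4,5-trimethyl-1,3-dioxolan-2-yl]bicyclo[2.2.2]oct-5-en-2-one | O=C1[C@@](C)(O)[C@H]2C[C@H](C3(C)O[C@H](C)[C@@H](C)O3)[C@@H]1C=C2C | intermediate
8 | 3,5-dimethyl-3-(triethylsilyloxy)-7-endo-[(4R,5R)-2,4,5-trimethyl-1,3-dioxolan-2-yl]bicyclo[2.2.2]oct-5-en-2-one | O=C1[C@@](C)(O[Si](CC)(CC)CC)[C@H]2C[C@H](C3(C)O[C@H](C)[C@@H](C)O3)[C@@H]1C=C2C | intermediate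
9 | vinylmagnesium bromide | C=C[Mg]Br | starting material
10 | 3,5-dimethyl-3-(triethylsilyloxy)-7-endo-[(4R,5R)-2,4,5-trimethyl-1,3-dioxolan-2-yl]-2-vinylbicyclo[2.2.2]oct-5-en-2-ol (vinyl syn to the C5=C6 bridge) | C=C[C@]1(O)[C@@](C)(O[Si](CC)(CC)CC)[C@H]2C[C@H](C3(C)O[C@H](C)[C@@H](C)O3)[C@@H]1C=C2C | intermediate
11 | potassium alkoxide of 10 (formed in the flask) | C=C[C@]1([O-])[C@@](C)(O[Si](CC)(CC)CC)[C@H]2C[C@H](C3(C)O[C@H](C)[C@@H](C)O3)[C@@H]1C=C2C.[K+] | intermediate
12 | potassium C2=C3 enolate of 13 (formed in the flask) | CC3(O[C@H](C)[C@@H](C)O3)[C@H]1C[C@@H]2[C@](C)(O[Si](CC)(CC)CC)C([O-])=CC[C@]2(C)C=C1.[K+] | intermediate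
13 | 4α-(triethylsilyloxy)-11,11-[(2R,3R)-butane-2,3-diyldioxy]-12-nor-5β-eudesm-8-en-3-one (cis-fused; 7β side chain, 10β-methyl) | CC3(O[C@H](C)[C@@H](C)O3)[C@H]1C[C@@H]2[C@](C)(O[Si](CC)(CC)CC)C(=O)CC[C@]2(C)C=C1 | intermediate
14 | 4α-hydroxy-11,11-[(2R,3R)-butane-2,3-diyldioxy]-12-nor-5β-eudesm-8-en-3-one | CC3(O[C@H](C)[C@@H](C)O3)[C@H]1C[C@@H]2[C@](C)(O)C(=O)CC[C@]2(C)C=C1 | intermediate
15 | 4α-chlorosulfinyloxy derivative of 14 (formed in the flask) | CC3(O[C@H](C)[C@@H](C)O3)[C@H]1C[C@@H]2[C@](C)(OS(=O)Cl)C(=O)CC[C@]2(C)C=C1 | intermediate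
16 | 11,11-[(2R,3R)-butane-2,3-diyldioxy]-12-noreudesma-4,8-dien-3-one | CC3(O[C@H](C)[C@@H](C)O3)[C@H]1CC2=C(C)C(=O)CC[C@]2(C)C=C1 | intermediate
17 | 8β-acetoxy-9α-iodo-11,11-[(2R,3R)-butane-2,3-diyldioxy]-12-noreudesm-4-en-3-one | CC3(O[C@H](C)[C@@H](C)O3)[C@H]1CC2=C(C)C(=O)CC[C@]2(C)[C@H](I)[C@H]1OC(C)=O | intermediate
18 | 8β-acetoxy-11,11-[(2R,3R)-butane-2,3-diyldioxy]-12-noreudesm-4-en-3-one | CC3(O[C@H](C)[C@@H](C)O3)[C@H]1CC2=C(C)C(=O)CC[C@]2(C)C[C@H]1OC(C)=O | intermediate
19 | 8β-acetoxy-11,11-[(2R,3R)-butane-2,3-diyldioxy]-12-noreudesm-4-en-3β-ol | CC3(O[C@H](C)[C@@H](C)O3)[C@H]1CC2=C(C)[C@@H](O)CC[C@]2(C)C[C@H]1OC(C)=O | intermediate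
20 | 8β-acetoxy-3β-(isobutyryloxy)-11,11-[(2R,3R)-butane-2,3-diyldioxy]-12-noreudesm-4-ene | CC3(O[C@H](C)[C@@H](C)O3)[C@H]1CC2=C(C)[C@@H](OC(=O)C(C)C)CC[C@]2(C)C[C@H]1OC(C)=O | intermediate
21 | 8β-acetoxy-3β-(isobutyryloxy)-12-noreudesm-4-en-11-one (7β-acetyl) | CC(=O)[C@H]1CC2=C(C)[C@@H](OC(=O)C(C)C)CC[C@]2(C)C[C@H]1OC(C)=O | intermediate
22 | potassium C11=C13 enolate of 21 (formed in the flask) | C=C([O-])[C@H]1CC2=C(C)[C@@H](OC(=O)C(C)C)CC[C@]2(C)C[C@H]1OC(C)=O.[K+] | intermediate
23 | 8β-acetoxy-3β-(isobutyryloxy)-12-noreudesma-4,11(13)-dien-11-yl trifluoromethanesulfonate | C=C(OS(=O)(=O)C(F)(F)F)[C@H]1CC2=C(C)[C@@H](OC(=O)C(C)C)CC[C@]2(C)C[C@H]1OC(C)=O | intermediate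
24 | methyl 8β-acetoxy-3β-(isobutyryloxy)eudesma-4,11(13)-dien-12-oate | C=C(C(=O)OC)[C@H]1CC2=C(C)[C@@H](OC(=O)C(C)C)CC[C@]2(C)C[C@H]1OC(C)=O | intermediate
25 | methyl 8β-acetoxy-5α-hydroperoxy-3β-(isobutyryloxy)eudesma-4(15),11(13)-dien-12-oate (CNP0244758.1) | C=C(C(=O)OC)[C@H]1C[C@@]2(OO)C(=C)[C@@H](OC(=O)C(C)C)CC[C@]2(C)C[C@H]1OC(C)=O | target

**Total step count:** 17
**Longest linear sequence:** 17 steps, from 2,4-dimethylphenol (1) to 25.

**Steps most likely to fail**

Step 7 (key step). What may go wrong: transfer of the triethylsilyl group to the potassium alkoxide, or cleavage of the alkoxide by loss of the vinyl group, outruns the sigmatropic shift. The fallback sets out from 10 and returns at 13 and replaces the anionic by the neutral thermal variant. The tertiary alcohol of 10 is capped with N-(trimethylsilyl)imidazole to give 3,5-dimethyl-3-(triethylsilyloxy)-2-(trimethylsilyloxy)-7-endo-[(4R,5R)-2,4,5-trimethyl-1,3-dioxolan-2-yl]-2-vinylbicyclo[2.2.2]oct-5-ene F1. Heating in diphenyl ether at about 220 °C (or flash vacuum pyrolysis) should effect the thermal siloxy-Cope rearrangement to the enol ether 3-(trimethylsilyloxy)-4α-(triethylsilyloxy)-11,11-[(2R,3R)-butane-2,3-diyldioxy]-12-nor-5β-eudesma-2,8-diene F2. Citric acid in methanol then removes only the enol silyl group and returns 13. No alkoxide is present, so silyl transfer and anionic cleavage are excluded.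

Step 9. What may go wrong: proton loss from the C15 methyl group (giving the exocyclic enone), or acyloin-type rearrangement of the ketol, competes with elimination toward C5. The fallback sets out from 13 and returns at 16 and removes the C4 oxygen reductively before the alkene is introduced. SmI2 in THF/MeOH at −78 °C should cleave the α-silyloxy group to give the 4-methyl ketone 11,11-[(2R,3R)-butane-2,3-diyldioxy]-12-nor-5β-eudesm-8-en-3-one F3 (both C4 epimers usable). Me3SiCl, NaI and Et3N in MeCN convert it into the more substituted silyl enol ether 3-(trimethylsilyloxy)-11,11-[(2R,3R)-butane-2,3-diyldioxy]-12-nor-5β-eudesma-3,8-diene F4. Saegusa–Ito oxidation with Pd(OAc)2 in MeCN, by β-hydride elimination toward C5, should then give 16.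

Step 10. What may go wrong: capture of the iodonium ion at the hindered axial C8 position is slow, so that iodination of the enone through its dienol takes over. The fallback sets out from 16 and returns at 20 and introduces the C8 oxygen by hydroboration after the enone has been reduced.
- Luche reduction (NaBH4, CeCl3·7H2O, MeOH) gives 11,11-[(2R,3R)-butane-2,3-diyldioxy]-12-noreudesma-4,8-dien-3β-ol F5.
- Isobutyryl chloride, pyridine and DMAP give 3β-(isobutyryloxy)-11,11-[(2R,3R)-butane-2,3-diyldioxy]-12-noreudesma-4,8-diene F6.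
- BH3·THF at 0 °C should add to the disubstituted C8=C9 alkene from the α face with boron at C8, away from the quaternary C10, while the tetrasubstituted C4=C5 alkene reacts far more slowly. NaBO3 oxidation gives 3β-(isobutyryloxy)-11,11-[(2R,3R)-butane-2,3-diyldioxy]-12-noreudesm-4-en-8α-ol F7.
- Dess–Martin periodinane gives 3β-(isobutyryloxy)-11,11-[(2R,3R)-butane-2,3-diyldioxy]-12-noreudesm-4-en-8-one F8.
- LiBH(s-Bu)3 at −78 °C delivers hydride equatorially, opposite the axial C14 methyl, to give the axial alcohol 3β-(isobutyryloxy)-11,11-[(2R,3R)-butane-2,3-diyldioxy]-12-noreudesm-4-en-8β-ol F9.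
- Ac2O, DMAP and Et3N return 20.

**Further compounds**
F1 | step 7 | 3,5-dimethyl-3-(triethylsilyloxy)-2-(trimethylsilyloxy)-7-endo-[(4R,5R)-2,4,5-trimethyl-1,3-dioxolan-2-yl]-2-vinylbicyclo[2.2.2]oct-5-ene | C=C[C@]1(O[Si](C)(C)C)[C@@](C)(O[Si](CC)(CC)CC)[C@H]2C[C@H](C3(C)O[C@H](C)[C@@H](C)O3)[C@@H]1C=C2C
F2 | step 7 | 3-(trimethylsilyloxy)-4α-(triethylsilyloxy)-11,11-[(2R,3R)-butane-2,3-diyldioxy]-12-nor-5β-eudesma-2,8-diene | CC3(O[C@H](C)[C@@H](C)O3)[C@H]1C[C@@H]2[C@](C)(O[Si](CC)(CC)CC)C(O[Si](C)(C)C)=CC[C@]2(C)C=C1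
F3 | step 9 | 11,11-[(2R,3R)-butane-2,3-diyldioxy]-12-nor-5β-eudesm-8-en-3-one (C4 epimers) | CC3(O[C@H](C)[C@@H](C)O3)[C@H]1C[C@@H]2C(C)C(=O)CC[C@]2(C)C=C1
F4 | step 9 | 3-(trimethylsilyloxy)-11,11-[(2R,3R)-butane-2,3-diyldioxy]-12-nor-5β-eudesma-3,8-diene | CC3(O[C@H](C)[C@@H](C)O3)[C@H]1C[C@@H]2C(C)=C(O[Si](C)(C)C)CC[C@]2(C)C=C1
F5 | step 10 | 11,11-[(2R,3R)-butane-2,3-diyldioxy]-12-noreudesma-4,8-dien-3β-ol | CC3(O[C@H](C)[C@@H](C)O3)[C@H]1CC2=C(C)[C@@H](O)CC[C@]2(C)C=C1
F6 | step 10 | 3β-(isobutyryloxy)-11,11-[(2R,3R)-butane-2,3-diyldioxy]-12-noreudesma-4,8-diene | CC3(O[C@H](C)[C@@H](C)O3)[C@H]1CC2=C(C)[C@@H](OC(=O)C(C)C)CC[C@]2(C)C=C1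
F7 | step 10 | 3β-(isobutyryloxy)-11,11-[(2R,3R)-butane-2,3-diyldioxy]-12-noreudesm-4-en-8α-ol | CC3(O[C@H](C)[C@@H](C)O3)[C@H]1CC2=C(C)[C@@H](OC(=O)C(C)C)CC[C@]2(C)C[C@@H]1O
F8 | step 10 | 3β-(isobutyryloxy)-11,11-[(2R,3R)-butane-2,3-diyldioxy]-12-noreudesm-4-en-8-one | CC3(O[C@H](C)[C@@H](C)O3)[C@H]1CC2=C(C)[C@@H](OC(=O)C(C)C)CC[C@]2(C)CC1=O
F9 | step 10 | 3β-(isobutyryloxy)-11,11-[(2R,3R)-butane-2,3-diyldioxy]-12-noreudesm-4-en-8β-ol | CC3(O[C@H](C)[C@@H](C)O3)[C@H]1CC2=C(C)[C@@H](OC(=O)C(C)C)CC[C@]2(C)C[C@H]1O
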